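**Retrosynthetic overview**
1. Last operation: the α-methylene lactone and the free side-chain hydroxyl are unveiled together (E1cB loss of a 13-acyloxy group, then desilylation); the C8 and C13 esters come from one acid.
2. Ten-membered ring (third ring): ring-closing metathesis that forms the C1=C10 Z-alkene.
3. Key C7–C8 bond: conjugate addition of an α-hydroxyalkyl radical (C–H abstraction from a C5 alkenol) to a 3-(hydroxymethyl)butenolide, anti to the C6 substituent.
4. Butenolide (second ring): ring-closing metathesis of a 2-(hydroxymethyl)acrylate, reached by Mitsunobu inversion at C6 and Baylis–Hillman hydroxymethylation.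
5. Oxirane (first ring) with C4/C5/C6: Sharpless kinetic resolution of a racemic dienyl carbinol made by enyne carboalumination and addition to an enal.

Positions are given in germacrane numbering (ring C1–C10, lactone carbons C11–C13, C14 on C10, C15 on C4). The target is 4R,5R,6S,7R,8R with a 1(10)Z alkene and a 2E side chain.
Assumption: 2-[(tert-butyldimethylsilyl)oxy]acetaldehyde (13) is bought as such; its silyl group is a protecting group, so the fragment it contributes is C2O.

**Step 1**
Reactants: 1 hex-1-en-5-yne; 2 prop-2-enal (acrolein)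
Product: 5 rac-(4E)-5-methylnona-1,4,8-trien-3-ol, via alkenylalane 3 (not isolated), via lithium alanate 4 (not isolated)
Conditions: AlMe3 (2.5 equiv), Cp2ZrCl2 (0.25 equiv), CH2Cl2, 0 °C to rt; evaporate excess AlMe3; n-BuLi, hexane/THF, −78 °C; then 2, −78 to 0 °C; aq. potassium sodium tartrate
Reagents that add atoms: trimethylaluminium, C[Al](C)C
Why: Negishi zirconium-catalysed syn-carboalumination puts CH3 on the internal and Al on the terminal alkyne carbon on the same side, which fixes the E trisubstituted C4=C5 alkene, and the alanate then adds 1,2 to the enal to give the racemic bis-allylic alcohol; the isolated terminal alkene is untouched.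

**Step 2**
Reactants: 5 rac-(4E)-5-methylnona-1,4,8-trien-3-ol
Product: 6 (1R)-1-[(2R,3R)-3-(but-3-en-1-yl)-3-methyloxiran-2-yl]prop-2-en-1-ol
Conditions: Ti(O-i-Pr)4 (10 mol%), D-(−)-diisopropyl tartrate (14 mol%), t-BuOOH (0.55 equiv), 4 Å molecular sieves, CH2Cl2, −20 °C
Reagents that add atoms: tert-butyl hydroperoxide, CC(C)(C)OO
Why: Sharpless kinetic resolution (asymmetric epoxidation): with the D-(−)-tartrate the titanium complex epoxidises only the (R)-alcohol at the allylic trisubstituted alkene, on the face that gives 4R,5R, and as always in this resolution the product is the erythro epoxy alcohol (C6 R); the (S)-alcohol stays behind, the vinyl and butenyl alkenes are far slower, and the reaction is stopped near 45% conversion because the cis-methyl group lowers the rate ratio.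

**Step 3**
Reactants: 6 (1R)-1-[(2R,3R)-3-(but-3-en-1-yl)-3-methyloxiran-2-yl]prop-2-en-1-ol; 7 prop-2-enoic acid (acrylic acid)
Product: 8 (1S)-1-[(2R,3R)-3-(but-3-en-1-yl)-3-methyloxiran-2-yl]prop-2-en-1-yl prop-2-enoate
Conditions: PPh3, DIAD, THF, 0 °C (betaine preformed); then 6 and 7, −20 °C to rt
Reagents that add atoms: none
Why: Mitsunobu esterification: SN2 displacement of the oxyphosphonium by acrylate inverts C6 from R to the required S (erythro to threo) and installs the acrylate in the same operation; preforming the betaine keeps free PPh3 away from acrylic acid.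

**Step 4**
Reactants: 8 (1S)-1-[(2R,3R)-3-(but-3-en-1-yl)-3-methyloxiran-2-yl]prop-2-en-1-yl prop-2-enoate
Product: 9 (1S)-1-[(2R,3R)-3-(but-3-en-1-yl)-3-methyloxiran-2-yl]prop-2-en-1-yl 2-(hydroxymethyl)prop-2-enoate
Conditions: DABCO (1 equiv), 37% aq. HCHO, 1,4-dioxane/H2O, rt
Reagents that add atoms: formaldehyde, C=O
Why: Morita–Baylis–Hillman reaction: DABCO adds to the acrylate and the ammonium enolate takes up formaldehyde, giving the 2-(hydroxymethyl)acrylate (future C13) under conditions that leave the epoxide and the allylic ester alone; no stereocentre is touched.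

**Step 5**
Reactants: 9 (1S)-1-[(2R,3R)-3-(but-3-en-1-yl)-3-methyloxiran-2-yl]prop-2-en-1-yl 2-(hydroxymethyl)prop-2-enoate
Product: 10 (5S)-5-[(2R,3R)-3-(but-3-en-1-yl)-3-methyloxiran-2-yl]-3-(hydroxymethyl)furan-2(5H)-one
Conditions: second-generation Grubbs catalyst RuCl2(=CHPh)(H2IMes)(PCy3) (5 mol%), CH2Cl2 (5 mM), 40 °C
Reagents that add atoms: none
Why: Ring-closing metathesis between the C7 vinyl group and the 1,1-disubstituted acrylate closes the five-membered butenolide and loses ethene; the only other ring the butenyl alkene could close with the vinyl group is seven-membered with a trans-fused epoxide, and C6 is not affected.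

**Step 6 (key step)**
Reactants: 10 (5S)-5-[(2R,3R)-3-(but-3-en-1-yl)-3-methyloxiran-2-yl]-3-(hydroxymethyl)furan-2(5H)-one; 11 3-methylbut-3-en-1-ol
Product: 12 (4R,5S)-5-[(2R,3R)-3-(but-3-en-1-yl)-3-methyloxiran-2-yl]-4-[(1R)-1-hydroxy-3-methylbut-3-en-1-yl]-3-(hydroxymethyl)oxolan-2-one (C3 epimers)
Conditions: [Ir(dF(CF3)ppy)2(dtbbpy)]PF6 (1 mol%), quinuclidine (10 mol%), Bu4N(H2PO4) (25 mol%), 11 (10 equiv), MeCN, blue LEDs (450 nm), rt
Reagents that add atoms: none
Why: Photoredox/hydrogen-atom-transfer α-hydroxy C–H alkylation (Giese-type radical conjugate addition): the quinuclidine radical cation abstracts the hydridic, phosphate-activated carbinol C–H of 11, the nucleophilic α-hydroxyalkyl radical adds to C7 of the butenolide on the face anti to the C6 oxiranyl group (sets C7 R, 6,7-trans), and the α-acyl radical is reduced and protonated at C11; because hydroxide cannot leave from that enolate, no exo-methylene lactone (a better radical acceptor than 10) is formed at this stage; C8 is not controlled by the butenolide (about 1:1 to 2:1 expected) and the 8R diol 12 is separated by chromatography; the reaction type is known for acrylates, its use on a trisubstituted butenolide is an untested extension.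

**Step 7**
Reactants: 13 2-[(tert-butyldimethylsilyl)oxy]acetaldehyde; 14 2-methylpropanedioic acid (methylmalonic acid)
Product: 15 (2E)-4-[(tert-butyldimethylsilyl)oxy]-2-methylbut-2-enoic acid
Conditions: pyridine, piperidine (cat.), 70 °C
Reagents that add atoms: none
Why: Knoevenagel–Doebner condensation: aldol addition of methylmalonic acid followed by decarboxylative dehydration can give only the α,β-unsaturated acid (no alkylidene malonate is possible), with CO2H trans to the CH2OTBS group (E).

**Step 8**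
Reactants: 12 (4R,5S)-5-[(2R,3R)-3-(but-3-en-1-yl)-3-methyloxiran-2-yl]-4-[(1R)-1-hydroxy-3-methylbut-3-en-1-yl]-3-(hydroxymethyl)oxolan-2-one; 15 (2E)-4-[(tert-butyldimethylsilyl)oxy]-2-methylbut-2-enoic acid (2.5 equiv)
Product: 17 bis-ester of 12, acylated at O8 and O13 by the (2E)-4-[(tert-butyldimethylsilyl)oxy]-2-methylbut-2-enoyl group (8R retained; C11 epimers), via mixed anhydride 16 (not isolated)
Conditions: 2,4,6-Cl3C6H2COCl, Et3N, THF, rt; then 12, DMAP, toluene, rt
Reagents that add atoms: none
Why: Yamaguchi esterification acylates both hydroxyl groups with retention, so C8 keeps its R configuration and gains the side chain, while the second acyl group turns O13 into the leaving group needed in step 10.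

**Step 9**
Reactants: 17 bis-ester of 12
Product: 18 (1(10)Z,4R,5R,6S,7R,8R)-4,5-epoxy-8,13-bis{[(2E)-4-[(tert-butyldimethylsilyl)oxy]-2-methylbut-2-enoyl]oxy}-11,13-dihydrogermacr-1(10)-en-12,6-olide (C11 epimers)
Conditions: second-generation Hoveyda–Grubbs catalyst RuCl2(=CH-C6H4-2-O-i-Pr)(H2IMes) (15 mol%), toluene (1 mM), 80 °C
Reagents that add atoms: none
Why: Ring-closing metathesis of the monosubstituted C1 alkene with the 1,1-disubstituted C10 alkene under high dilution; the trans-lactone holds the two arms on adjacent carbons, a ten-membered ring accepts the Z trisubstituted alkene far more easily than the strained E isomer, and with C11=C13 still masked there is no acrylate to compete.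

**Step 10**
Reactants: 18 macrocyclic bis-ester
Product: 20 (1(10)Z,4R,5R,6S,7R,8R)-4,5-epoxy-8-{[(2E)-4-hydroxy-2-methylbut-2-enoyl]oxy}germacra-1(10),11(13)-dien-12,6-olide (CNP0198076.5), via silyl ether 19 (not isolated)
Conditions: DBU, THF, 0 °C; then Et3N·3HF, rt (one pot)
Reagents that add atoms: none
Why: DBU removes the acidic C11–H and the enolate expels the 13-carboxylate (E1cB elimination) to unveil the α-methylene lactone, then fluoride cleaves the primary allylic silyl ether under near-neutral conditions that spare the acid-sensitive epoxide; no stereocentre is involved.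

**Compound list**
1 | hex-1-en-5-yne | C=CCCC#C | starting material
2 | prop-2-enal (acrolein) | C=CC=O | starting material
3 | dimethyl[(1E)-2-methylhexa-1,5-dien-1-yl]alumane | C=CCC/C(C)=C/[Al](C)C | intermediate (not isolated)
4 | lithium butyl(dimethyl)[(1E)-2-methylhexa-1,5-dien-1-yl]aluminate | [Li+].CCCC[Al-](C)(C)/C=C(\C)CCC=C | intermediate (not isolated)
5 | rac-(4E)-5-methylnona-1,4,8-trien-3-ol | C=CC(O)/C=C(\C)CCC=C | intermediate
6 | (1R)-1-[(2R,3R)-3-(but-3-en-1-yl)-3-methyloxiran-2-yl]prop-2-en-1-ol | C=C[C@@H](O)[C@H]1O[C@]1(C)CCC=C | intermediate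
7 | prop-2-enoic acid (acrylic acid) | C=CC(=O)O | starting material
8 | (1S)-1-[(2R,3R)-3-(but-3-en-1-yl)-3-methyloxiran-2-yl]prop-2-en-1-yl prop-2-enoate | C=CC(=O)O[C@@H](C=C)[C@H]1O[C@]1(C)CCC=C | intermediate
9 | (1S)-1-[(2R,3R)-3-(but-3-en-1-yl)-3-methyloxiran-2-yl]prop-2-en-1-yl 2-(hydroxymethyl)prop-2-enoate | C=C(CO)C(=O)O[C@@H](C=C)[C@H]1O[C@]1(C)CCC=C | intermediate
10 | (5S)-5-[(2R,3R)-3-(but-3-en-1-yl)-3-methyloxiran-2-yl]-3-(hydroxymethyl)furan-2(5H)-one | O=C1O[C@@H](C=C1CO)[C@H]2O[C@]2(C)CCC=C | intermediate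
11 | 3-methylbut-3-en-1-ol | C=C(C)CCO | starting material
12 | (4R,5S)-5-[(2R,3R)-3-(but-3-en-1-yl)-3-methyloxiran-2-yl]-4-[(1R)-1-hydroxy-3-methylbut-3-en-1-yl]-3-(hydroxymethyl)oxolan-2-one (C3 epimers) | O=C1O[C@@H]([C@@H]([C@H](O)CC(C)=C)C1CO)[C@H]2O[C@]2(C)CCC=C | intermediate
13 | 2-[(tert-butyldimethylsilyl)oxy]acetaldehyde | CC(C)(C)[Si](C)(C)OCC=O | starting material
14 | 2-methylpropanedioic acid (methylmalonic acid) | CC(C(=O)O)C(=O)O | starting material
15 | (2E)-4-[(tert-butyldimethylsilyl)oxy]-2-methylbut-2-enoic acid | C/C(=C\CO[Si](C)(C)C(C)(C)C)C(=O)O | intermediate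
16 | (2E)-4-[(tert-butyldimethylsilyl)oxy]-2-methylbut-2-enoic 2,4,6-trichlorobenzoic anhydride | CC(C)(C)[Si](C)(C)OC/C=C(\C)C(=O)OC(=O)c1c(Cl)cc(Cl)cc1Cl | intermediate (not isolated)
17 | [(4R,5S)-5-[(2R,3R)-3-(but-3-en-1-yl)-3-methyloxiran-2-yl]-4-[(1R)-1-{[(2E)-4-[(tert-butyldimethylsilyl)oxy]-2-methylbut-2-enoyl]oxy}-3-methylbut-3-en-1-yl]-2-oxooxolan-3-yl]methyl (2E)-4-[(tert-butyldimethylsilyl)oxy]-2-methylbut-2-enoate (C3 epimers) | O=C1O[C@@H]([C@@H]([C@H](OC(=O)/C(C)=C/CO[Si](C)(C)C(C)(C)C)CC(C)=C)C1COC(=O)/C(C)=C/CO[Si](C)(C)C(C)(C)C)[C@H]2O[C@]2(C)CCC=C | intermediate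
18 | (1(10)Z,4R,5R,6S,7R,8R)-4,5-epoxy-8,13-bis{[(2E)-4-[(tert-butyldimethylsilyl)oxy]-2-methylbut-2-enoyl]oxy}-11,13-dihydrogermacr-1(10)-en-12,6-olide (C11 epimers) | C(OC(=O)/C(C)=C/CO[Si](C)(C)C(C)(C)C)C1C(=O)O[C@H]2[C@H]1[C@H](OC(=O)/C(C)=C/CO[Si](C)(C)C(C)(C)C)C/C(C)=C\CC[C@@]1(C)O[C@H]21 | intermediate
19 | (1(10)Z,4R,5R,6S,7R,8R)-4,5-epoxy-8-{[(2E)-4-[(tert-butyldimethylsilyl)oxy]-2-methylbut-2-enoyl]oxy}germacra-1(10),11(13)-dien-12,6-olide | C=C1C(=O)O[C@H]2[C@H]1[C@H](OC(=O)/C(C)=C/CO[Si](C)(C)C(C)(C)C)C/C(C)=C\CC[C@@]1(C)O[C@H]21 | intermediate (not isolated)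
20 | (1(10)Z,4R,5R,6S,7R,8R)-4,5-epoxy-8-{[(2E)-4-hydroxy-2-methylbut-2-enoyl]oxy}germacra-1(10),11(13)-dien-12,6-olide (CNP0198076.5) | C=C1C(=O)O[C@H]2[C@H]1[C@H](OC(=O)/C(C)=C/CO)C/C(C)=C\CC[C@@]1(C)O[C@H]21 | target

**Step count**
Total: 10 steps. Longest linear sequence: 9 steps (steps 1–6 and 8–10); step 7 is a one-step branch for the side-chain acid.

**Three steps most likely to fail**

Step 6 (radical C7–C8 bond formation). The butenolide controls C7 but not C8, so a large share of the material may be the C8 epimer. That epimer can also translactonise to a trans 8,12-olide, and hydrogen abstraction at the CH2OH group of 10 competes unless 11 is in large excess. The fallback sets out from 10 and comes back at 17, and it fixes C8 by inversion instead of in the radical step. The epimer formed in the same reaction, (4R,5S)-5-[(2R,3R)-3-(but-3-en-1-yl)-3-methyloxiran-2-yl]-4-[(1S)-1-hydroxy-3-methylbut-3-en-1-yl]-3-(hydroxymethyl)oxolan-2-one F1, is isolated and treated with 15 (3 equiv), PPh3 and DIAD in toluene. This double Mitsunobu esterification acylates the primary hydroxyl and inverts C8 to R, giving 17.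

Step 9 (ten-membered ring-closing metathesis). Oligomerisation through the unhindered C1 alkene can outrun closure onto the 1,1-disubstituted alkene. The fallback sets out from 12 and comes back at 18, and it closes the ring before acylation on a tethered substrate. Diol 12 with (t-Bu)2Si(OTf)2 and 2,6-lutidine gives the 8,13-O-(di-tert-butylsilanediyl) derivative of 12 F2, a seven-membered dioxasilepane. With O8 tied to O13, an 8R centre must hold C9 gauche to C6, turned toward the other arm. Ring-closing metathesis then gives the ten-membered (1(10)Z) silylene F3. Bu4NF/AcOH releases (1(10)Z,4R,5R,6S,7R,8R)-4,5-epoxy-8,13-dihydroxy-11,13-dihydrogermacr-1(10)-en-12,6-olide F4, and Yamaguchi acylation with 15 gives 18.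

Step 3 (Mitsunobu inversion at the epoxy vinyl carbinol). SN2′ attack at the vinyl terminus, elimination or epoxide participation may compete at this hindered allylic centre. The fallback sets out from 5 and comes back at 8, and it takes C6 from the other enantiomer. The resolution of step 2 is run to about 60% conversion, which leaves (3S,4E)-5-methylnona-1,4,8-trien-3-ol F5 in high enantiomeric purity. mCPBA (NaHCO3, CH2Cl2, 0 °C) epoxidises the allylic trisubstituted alkene under hydroxyl direction and A(1,3) control to the threo epoxy alcohol (1S)-1-[(2R,3R)-3-(but-3-en-1-yl)-3-methyloxiran-2-yl]prop-2-en-1-ol F6. Acryloyl chloride and Et3N then esterify with retention to 8.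

**Further compounds**
F1 | step 6 | (4R,5S)-5-[(2R,3R)-3-(but-3-en-1-yl)-3-methyloxiran-2-yl]-4-[(1S)-1-hydroxy-3-methylbut-3-en-1-yl]-3-(hydroxymethyl)oxolan-2-one (C3 epimers) | O=C1O[C@@H]([C@@H]([C@@H](O)CC(C)=C)C1CO)[C@H]2O[C@]2(C)CCC=C
F2 | step 9 | 8,13-O-(di-tert-butylsilanediyl) derivative of 12 (2,2-di-tert-butyl-1,3,2-dioxasilepane fused to the lactone at C7–C11) | O=C1O[C@@H]([C@H]2[C@@H](CC(C)=C)O[Si](C(C)(C)C)(C(C)(C)C)OCC12)[C@H]3O[C@]3(C)CCC=C
F3 | step 9 | (1(10)Z,4R,5R,6S,7S,8R)-8,13-O-(di-tert-butylsilanediyl)-4,5-epoxy-8,13-dihydroxy-11,13-dihydrogermacr-1(10)-en-12,6-olide | C5C1C(=O)O[C@H]2[C@H]1[C@H](O[Si](C(C)(C)C)(C(C)(C)C)O5)C/C(C)=C\CC[C@@]1(C)O[C@H]21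
F4 | step 9 | (1(10)Z,4R,5R,6S,7R,8R)-4,5-epoxy-8,13-dihydroxy-11,13-dihydrogermacr-1(10)-en-12,6-olide | OCC1C(=O)O[C@H]2[C@H]1[C@H](O)C/C(C)=C\CC[C@@]1(C)O[C@H]21
F5 | step 3 | (3S,4E)-5-methylnona-1,4,8-trien-3-ol | C=C[C@H](O)/C=C(\C)CCC=C
F6 | step 3 | (1S)-1-[(2R,3R)-3-(but-3-en-1-yl)-3-methyloxiran-2-yl]prop-2-en-1-ol | C=C[C@H](O)[C@H]1O[C@]1(C)CCC=C
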